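Remark on the chemistry: atoms are numbered as in cembranolides (C1 ring-fusion CH, C2 lactone O–CH, C3=C4 and C7=C8 methyl-bearing olefins, C11–C12 oxirane, C13 CH–O, C14 CH2, C15 lactone α-carbon, C16 C=O, C17 exocyclic CH2). The C13 oxygen is carried through the ring closure as a triethylsilyl ether, because this group can later be removed with buffered fluoride beside the α-methylene lactone and the oxirane.

## Analysis of the target

The target 29 is a cembranolide: a 14-membered carbocycle (C1–C14) fused cis at C1/C2 to an α-methylene-γ-butyrolactone (C15, C16, C17 and the oxygen on C2). The large ring holds two (E)-trisubstituted olefins (C3=C4, C7=C8), a trisubstituted oxirane at C11–C12 that derives from an (E)-olefin, and an acetoxy group at C13. The five stereocentres form two groups, C1/C2 (1S,2S, hydrogens cis on the lactone) and C11/C12/C13 (11R,12S,13R, oxirane oxygen and C13 oxygen erythro). The C14 methylene group separates the two groups, so neither can be trusted to control the other. The sensitive functions are the α-methylene lactone (a Michael acceptor that also reacts with metathesis catalysts and with diimide), the allylic C2–O bond (ionised by acid and by zerovalent palladium), the oxirane next to an oxygenated carbon (acid-labile, Payne migration when the C13 oxygen is an alkoxide) and the acetate. The synthesis is hard because a flexible 14-membered ring has to be closed without touching these groups, both trisubstituted olefins must be E, and the two stereo-groups must be set independently in the absolute sense. The strategy rests on the C9–C10 bond: it is the only ring CH2–CH2 bond flanked by an olefin carbon (C8) and by the oxirane carbon C11. It can therefore be made as a disubstituted olefin from a vinyl group on C8 and a vinyl group on C11, and then saturated selectively because every other ring olefin is trisubstituted.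

## Retrosynthetic reasoning

29 is taken back to alcohol 28 and to silyl ether 27. The acetate goes on last because it would not survive the enolate chemistry that builds the exocyclic methylene group. The forward steps must remove silicon without generating an alkoxide next to the oxirane.

The C15–C17 bond is cut next (27 to amine 25 to lactone 24). A lactone without its α-methylene group is inert to the metathesis catalyst and to hydrogen-transfer reduction, so C17 is added by a Mannich reaction and elimination only after both of those steps.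

The ring is opened at C9–C10: 24 comes from triene 23 by saturation of its one disubstituted olefin, and 23 from the open-chain tetraene 22 by ring-closing metathesis. Cutting at C3=C4 or C7=C8 would require a trisubstituted olefin of defined geometry to form during ring closure. Cutting at a saturated bond such as C5–C6 or C13–C14 would require carbanion or carbonyl chemistry beside the lactone and the oxirane. What is gained is a precursor in which all five stereocentres sit on two arms of a small cis-lactone. The forward reactions must achieve macrocyclisation at high dilution and then a chemoselective reduction.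

In 22 the two C–O bonds of the oxirane are disconnected, through epoxy alcohol 21 to dienol 20. The epoxidation is placed late because a vinyl oxirane would not survive the Lewis-acidic, acidic and thermal steps that build the rest of 20. The forward reaction must deliver oxygen to one face of C11=C12 only, under control of the C13 hydroxyl and a chiral catalyst.

The triene arm of 20 (through its silyl ether 19) is cut at C9=CH2 (methylenation of enal 18) and at C7=C8 (Wittig reaction of aldehyde 17 with ylide 2). Both are carbonyl olefinations with predictable E geometry, and both tolerate the lactone.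

17 is traced through allyl vinyl ether 16 to carbinol 15 and aldehyde 14. A [3,3] rearrangement forms the C5–C6 bond and the (E)-C3=C4 olefin together, and addition of an isopropenyl nucleophile forms C3–C4. This avoids an allyl–allyl coupling and the hydride or palladium reagents such a coupling would need, none of which the allylic lactone tolerates.

14 comes from alcohol 13, and 13 from epoxy alcohol 10 and alkyne 11 through ynol ether 12 (C1–C15 bond). Anti opening of a trans-oxirane at C1, followed by acylation of the C2 hydroxyl, gives the cis-lactone, so one asymmetric epoxidation fixes both C1 and C2.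

10 goes back to allylic alcohol 9, ester 8 and alcohol 7. 7 is the slow-reacting enantiomer of racemate 6, which is the vinylogous aldol adduct (C13–C14 bond) of dienal 3 and silyl dienol ether 5. 3 comes from 1 and 2, and 5 from 4. The dienal brings in C10–C13 with the E geometry and the vinyl group that the metathesis needs.

## Alternatives that were turned down

Alternative 1: Here the oxirane C–O bonds and the C13 configuration are disconnected on an acyclic C6–C14 chain. The racemic chloro alcohol A1 would be resolved with Ti(OiPr)4, D-(−)-diisopropyl tartrate and t-BuOOH, which epoxidise only the matching enantiomer on one face of C11=C12 and give the erythro epoxy chlorohydrin A2.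
- For: three of the five stereocentres come from one reagent-controlled step on a simple substrate, and the same Ti(OiPr)4/tartrate logic is in fact used in steps 4 and 15 of the chosen route.
- Against: at most half of A1 is used; the step decides neither the ring closure nor the cis-lactone; and the oxirane of A2 must then survive every later C–C bond formation (alkylation through the C14 chloride, lactone construction, macrocyclisation). A free C13 alkoxide can displace the chloride or trigger Payne migration.
- Comparison: A2 is an ordinary oxirane, more robust than the vinyl oxirane 21, and this alternative is stronger on that point. In exchange the chosen route epoxidises at step 15, after all organometallic and acidic steps, on an enantiopure alcohol so that no late material is lost, and its C11 substituent is the vinyl handle for ring closure.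

Alternative 2: The ring is cut at the bis-allylic C5–C6 bond. In the open bromo sulfone A3 the sulfonyl-stabilised allyl anion at C5 (LiN(SiMe3)2, high dilution) would displace the allylic bromide at C6 to give the macrocyclic sulfone A4.
- For: the closure is an irreversible C–C bond formation that does not depend on catalyst lifetime or on olefin equilibria; both trisubstituted olefins and the C15=C17 carbon are already in place; no sacrificial olefin is needed. As a ring-forming event it is as strong as metathesis or stronger.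
- Against: the C5 carbanion is allylic and vinylogously β to the C2 silyloxy group, so 1,4-elimination competes. The lactone cannot be present and is carried as three silyl ethers. After closure the sulfone must be removed reductively beside an oxirane and allylic ethers (transposition, C–O cleavage), the silyl ethers must be told apart, and C16 must be oxidised and lactonised.
- Comparison: the chosen route offers instead a neutral closure with the lactone intact and only a diimide reduction to clean up, with no auxiliary heteroatom to remove.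

Alternative 3: The ring is cut at C12–C13. In the ynal A5, Ni(cod)2 and PBu3 with Et3B would couple the C13 aldehyde with the C11≡C12 methyl alkyne to give the macrocyclic (E)-allylic alcohol A6.
- For: ring, C12–C13 bond, (E)-C11=C12 olefin and C13 carbinol arise in one neutral step. This is more step-economical at the ring-closing event than the chosen route and leaves no unsaturation to remove.
- Against: the C13 configuration would depend on macrocyclic diastereoselection from the remote C1 centre. The two alkyne substituents (methyl and primary alkyl) differ little, so C–C bond formation at C11 instead of C12 (a 13-membered ring) is a real risk. The oxirane would then have to be introduced on the macrocycle with the erythro sense dictated by ring conformation, and the lactone built afterwards.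
- Comparison: in the chosen route C11–C13 are fixed acyclically by reagent control and the ring closure creates no stereocentre. The price is a bond that must be reduced.

Key step: step 17

## Route

Step 1
Reactants: 1 acrolein (prop-2-enal); 2 2-(triphenyl-λ5-phosphanylidene)propanal
Product: 3 (2E)-2-methylpenta-2,4-dienal
Conditions: CH2Cl2, 25 °C
Reagents that add atoms: none
Why: Wittig olefination with a formyl-stabilised ylide; the reversible addition favours the (E)-enal, which places the future C13 trans to the vinyl group as the oxirane later requires.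

Step 2
Reactants: 4 ethyl (2E)-but-2-enoate
Product: 5 [(1-ethoxybuta-1,3-dien-1-yl)oxy]trimethylsilane (geometrical isomers at C1, inconsequential)
Conditions: LiN(iPr)2, THF–DMPU, −78 °C; Me3SiCl
Reagents that add atoms: chlorotrimethylsilane, C[Si](C)(C)Cl
Why: γ-Deprotonation of the crotonate gives the extended enolate, which is silylated on oxygen (silyl dienol ether formation).

Step 3
Reactants: 3 (2E)-2-methylpenta-2,4-dienal; 5 [(1-ethoxybuta-1,3-dien-1-yl)oxy]trimethylsilane
Product: 6 ethyl (2E,6E)-5-hydroxy-6-methylnona-2,6,8-trienoate (racemate)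
Conditions: BF3·OEt2, CH2Cl2, −78 °C; aq. NaHCO3
Reagents that add atoms: none
Why: Vinylogous Mukaiyama aldol addition; the Lewis-acid-activated aldehyde is attacked 1,2 by the unhindered γ-carbon of the dienol ether, giving the δ-hydroxy-(E)-enoate (C13–C14 bond).

Step 4
Reactants: 6 ethyl (2E,6E)-5-hydroxy-6-methylnona-2,6,8-trienoate (racemate)
Product: 7 ethyl (2E,5R,6E)-5-hydroxy-6-methylnona-2,6,8-trienoate
Conditions: Ti(OiPr)4 (cat.), L-(+)-diisopropyl tartrate, t-BuOOH (0.6 equiv), 4 Å molecular sieves, CH2Cl2, −20 °C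
Reagents that add atoms: none
Why: Sharpless kinetic resolution of a secondary allylic alcohol; with the L-(+)-tartrate the (5S)-carbinol is epoxidised much faster, so running past half conversion should leave the (5R)-alcohol, which is the C13 configuration of the target.

Step 5
Reactants: 7 ethyl (2E,5R,6E)-5-hydroxy-6-methylnona-2,6,8-trienoate
Product: 8 ethyl (2E,5R,6E)-5-[(tert-butyldimethylsilyl)oxy]-6-methylnona-2,6,8-trienoate
Conditions: t-BuMe2SiCl, imidazole, DMF, 25 °C
Reagents that add atoms: tert-butyldimethylsilyl chloride, CC(C)(C)[Si](C)(C)Cl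
Why: Silylation of the secondary alcohol; the ether must survive hydride, the alane, brief acid, a Grignard reagent and 120 °C.

Step 6
Reactants: 8 ethyl (2E,5R,6E)-5-[(tert-butyldimethylsilyl)oxy]-6-methylnona-2,6,8-trienoate
Product: 9 (2E,5R,6E)-5-[(tert-butyldimethylsilyl)oxy]-6-methylnona-2,6,8-trien-1-ol
Conditions: i-Bu2AlH, CH2Cl2, −78 °C; aq. potassium sodium tartrate
Reagents that add atoms: none
Why: 1,2-Reduction of the enoate to the (E)-allylic alcohol; the silyl ether and the diene are inert.

Step 7
Reactants: 9 (2E,5R,6E)-5-[(tert-butyldimethylsilyl)oxy]-6-methylnona-2,6,8-trien-1-ol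
Product: 10 [(2S,3S)-3-{(2R,3E)-2-[(tert-butyldimethylsilyl)oxy]-3-methylhexa-3,5-dien-1-yl}oxiran-2-yl]methanol
Conditions: Ti(OiPr)4 (cat.), L-(+)-diethyl tartrate, t-BuOOH, 4 Å molecular sieves, CH2Cl2, −20 °C
Reagents that add atoms: tert-butyl hydroperoxide, CC(C)(C)OO
Why: Sharpless asymmetric epoxidation of a primary (E)-allylic alcohol; the L-(+)-tartrate catalyst delivers oxygen to the face that gives the (2S,3S)-oxirane under reagent control. The diene has no free hydroxyl and is not touched.

Step 8
Reactants: 10 [(2S,3S)-3-{(2R,3E)-2-[(tert-butyldimethylsilyl)oxy]-3-methylhexa-3,5-dien-1-yl}oxiran-2-yl]methanol; 11 ethoxyethyne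
Product: 13 (4S,5R)-4-{(2R,3E)-2-[(tert-butyldimethylsilyl)oxy]-3-methylhexa-3,5-dien-1-yl}-5-(hydroxymethyl)oxolan-2-one, via ynol ether diol 12 (not isolated)
Conditions: 11, n-BuLi, toluene–hexane, 0 °C; Et2AlCl; then 10, 0 to 25 °C; aq. potassium sodium tartrate; crude 12, TsOH·H2O (cat.), wet CH2Cl2, 0 °C
Reagents that add atoms: water, O
Why: Hydroxyl-directed opening of the 2,3-epoxy alcohol by the alkynylalane takes place at the carbon remote from the hydroxymethyl group (C1) with inversion; acid hydration of the ynol ether through its ketene acetal then acylates the C2 hydroxyl to the five-membered lactone. Anti opening of the trans-oxirane puts C14 and C3 cis on the lactone, so C1 (inverted) and C2 (retained) both follow from step 7.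

Step 9
Reactants: 13 (4S,5R)-4-{(2R,3E)-2-[(tert-butyldimethylsilyl)oxy]-3-methylhexa-3,5-dien-1-yl}-5-(hydroxymethyl)oxolan-2-one
Product: 14 (2R,3S)-3-{(2R,3E)-2-[(tert-butyldimethylsilyl)oxy]-3-methylhexa-3,5-dien-1-yl}-5-oxooxolane-2-carbaldehyde
Conditions: Dess–Martin periodinane, NaHCO3, CH2Cl2, 0 to 25 °C
Reagents that add atoms: none
Why: Buffered Dess–Martin oxidation of the primary alcohol; the neutral conditions should not epimerise the α-acyloxy aldehyde at C2.

Step 10
Reactants: 14 (2R,3S)-3-{(2R,3E)-2-[(tert-butyldimethylsilyl)oxy]-3-methylhexa-3,5-dien-1-yl}-5-oxooxolane-2-carbaldehyde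
Product: 15 (4S,5R)-4-{(2R,3E)-2-[(tert-butyldimethylsilyl)oxy]-3-methylhexa-3,5-dien-1-yl}-5-(1-hydroxy-2-methylprop-2-en-1-yl)oxolan-2-one (both carbinol epimers)
Conditions: CH2=C(CH3)MgBr, THF, −78 °C
Reagents that add atoms: isopropenylmagnesium bromide, C=C(C)[Mg]Br
Why: Grignard 1,2-addition, chemoselective for the aldehyde over the lactone at low temperature (C3–C4 bond); the new carbinol centre is destroyed in step 11, so its configuration does not matter.

Step 11
Reactants: 15 (4S,5R)-4-{(2R,3E)-2-[(tert-butyldimethylsilyl)oxy]-3-methylhexa-3,5-dien-1-yl}-5-(1-hydroxy-2-methylprop-2-en-1-yl)oxolan-2-one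
Product: 17 (4S,5R)-4-{(2R,3E)-2-[(tert-butyldimethylsilyl)oxy]-3-methylhexa-3,5-dien-1-yl}-5-[(1E)-2-methyl-5-oxopent-1-en-1-yl]oxolan-2-one, via allyl vinyl ether 16 (not isolated)
Conditions: ethyl vinyl ether, Hg(OAc)2 (cat.), reflux; then toluene, 120 °C (sealed tube)
Reagents that add atoms: ethyl vinyl ether, C=COCC
Why: Vinyl transfer catalysed by divalent mercury, then Claisen rearrangement; the chair transition state with the lactone carbon pseudo-equatorial should give the (E)-C3=C4 olefin from either carbinol epimer. The same step forms the C5–C6 bond and leaves C7 as an aldehyde.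

Step 12
Reactants: 17 (4S,5R)-4-{(2R,3E)-2-[(tert-butyldimethylsilyl)oxy]-3-methylhexa-3,5-dien-1-yl}-5-[(1E)-2-methyl-5-oxopent-1-en-1-yl]oxolan-2-one; 2 2-(triphenyl-λ5-phosphanylidene)propanal
Product: 18 (4S,5R)-4-{(2R,3E)-2-[(tert-butyldimethylsilyl)oxy]-3-methylhexa-3,5-dien-1-yl}-5-[(1E,5E)-2,6-dimethyl-7-oxohepta-1,5-dien-1-yl]oxolan-2-one
Conditions: benzene, 80 °C
Reagents that add atoms: none
Why: Wittig reaction of the unhindered aldehyde with the stabilised ylide gives the (E)-C7=C8 enal; the α-branched enal product reacts much more slowly than the starting aldehyde.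

Step 13
Reactants: 18 (4S,5R)-4-{(2R,3E)-2-[(tert-butyldimethylsilyl)oxy]-3-methylhexa-3,5-dien-1-yl}-5-[(1E,5E)-2,6-dimethyl-7-oxohepta-1,5-dien-1-yl]oxolan-2-one
Product: 19 (4S,5R)-4-{(2R,3E)-2-[(tert-butyldimethylsilyl)oxy]-3-methylhexa-3,5-dien-1-yl}-5-[(1E,5E)-2,6-dimethylocta-1,5,7-trien-1-yl]oxolan-2-one
Conditions: Ph3PCH3Br, KN(SiMe3)2, THF, 0 °C; then 18, −78 to 0 °C
Reagents that add atoms: methyltriphenylphosphonium bromide, C[P+](c1ccccc1)(c1ccccc1)c1ccccc1.[Br-]
Why: Wittig methylenation of the enal gives the terminal vinyl group on C8; at low temperature the aldehyde reacts far faster than the lactone is enolised or attacked.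

Step 14
Reactants: 19 (4S,5R)-4-{(2R,3E)-2-[(tert-butyldimethylsilyl)oxy]-3-methylhexa-3,5-dien-1-yl}-5-[(1E,5E)-2,6-dimethylocta-1,5,7-trien-1-yl]oxolan-2-one
Product: 20 (4S,5R)-5-[(1E,5E)-2,6-dimethylocta-1,5,7-trien-1-yl]-4-[(2R,3E)-2-hydroxy-3-methylhexa-3,5-dien-1-yl]oxolan-2-one
Conditions: Bu4NF, AcOH, THF, 0 to 25 °C
Reagents that add atoms: none
Why: Fluoride cleavage of the silyl ether, buffered with acetic acid so that the lactone is not opened.

Step 15
Reactants: 20 (4S,5R)-5-[(1E,5E)-2,6-dimethylocta-1,5,7-trien-1-yl]-4-[(2R,3E)-2-hydroxy-3-methylhexa-3,5-dien-1-yl]oxolan-2-one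
Product: 21 (4S,5R)-5-[(1E,5E)-2,6-dimethylocta-1,5,7-trien-1-yl]-4-{(2R)-2-[(2R,3R)-3-ethenyl-2-methyloxiran-2-yl]-2-hydroxyethyl}oxolan-2-one
Conditions: Ti(OiPr)4 (cat.), D-(−)-diisopropyl tartrate, t-BuOOH, 4 Å molecular sieves, CH2Cl2, −20 °C
Reagents that add atoms: tert-butyl hydroperoxide, CC(C)(C)OO
Why: Sharpless epoxidation in the matched sense: the D-(−)-tartrate catalyst reacts fast with this (R)-carbinol and delivers oxygen to the C11=C12 face anti to C14, giving the erythro epoxy alcohol and setting C11 and C12. Only the olefin allylic to the hydroxyl is epoxidised; the vinyl group and the two remote trisubstituted olefins have no directing group.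

Step 16
Reactants: 21 (4S,5R)-5-[(1E,5E)-2,6-dimethylocta-1,5,7-trien-1-yl]-4-{(2R)-2-[(2R,3R)-3-ethenyl-2-methyloxiran-2-yl]-2-hydroxyethyl}oxolan-2-one
Product: 22 (4S,5R)-5-[(1E,5E)-2,6-dimethylocta-1,5,7-trien-1-yl]-4-{(2R)-2-[(2S,3R)-3-ethenyl-2-methyloxiran-2-yl]-2-[(triethylsilyl)oxy]ethyl}oxolan-2-one
Conditions: Et3SiCl, imidazole, 4-(dimethylamino)pyridine (cat.), DMF, 0 to 25 °C
Reagents that add atoms: chlorotriethylsilane, CC[Si](Cl)(CC)CC
Why: Silylation with an amine base only, so no alkoxide forms and Payne migration of the oxirane is avoided (the descriptor at the methyl-bearing oxirane carbon changes by priority only).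

Step 17
Reactants: 22 (4S,5R)-5-[(1E,5E)-2,6-dimethylocta-1,5,7-trien-1-yl]-4-{(2R)-2-[(2S,3R)-3-ethenyl-2-methyloxiran-2-yl]-2-[(triethylsilyl)oxy]ethyl}oxolan-2-one
Product: 23 (1S,2R,3E,7E,11R,12S,13R)-11,12-epoxy-13-[(triethylsilyl)oxy]cembra-3,7,9-trien-16,2-olide (C9=C10 as a mixture of geometrical isomers)
Conditions: second-generation Grubbs catalyst RuCl2(H2IMes)(PCy3)(=CHPh) (10 mol %), CH2Cl2 (1 mM), 40 °C
Reagents that add atoms: none
Why: Ring-closing olefin metathesis: the catalyst exchanges its benzylidene for one of the two monosubstituted vinyl groups, the new Ru alkylidene forms a ruthenacyclobutane with the other vinyl group, and cycloreversion releases ethene and the C9=C10 bond. The closest known reaction type is macrocyclic ring-closing metathesis between a 1,3-diene terminus and a vinyl oxirane. The 14-membered carbocycle is closed head to head between the vinyl carbon on C8 and the vinyl carbon on C11, with loss of the two terminal methylene carbons, at high dilution so that the intramolecular step outruns cross-metathesis. No stereocentre is created, and the geometry of the new olefin is irrelevant because step 18 saturates it. The step needs site selectivity for the two vinyl groups: the trisubstituted C3=C4 and C7=C8 olefins are too hindered for the catalyst, the methyl group on C8 blocks metathesis at the inner bond of the diene, and the lactone carries no α-methylene group that could compete as an acrylate. The cis fusion at C1/C2 holds both arms on the same face of the lactone and so brings the two termini together. The oxirane, the silyl ether and the lactone are inert to the neutral catalyst.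

Step 18
Reactants: 23 (1S,2R,3E,7E,11R,12S,13R)-11,12-epoxy-13-[(triethylsilyl)oxy]cembra-3,7,9-trien-16,2-olide
Product: 24 (1S,2R,3E,7E,11R,12S,13R)-11,12-epoxy-13-[(triethylsilyl)oxy]cembra-3,7-dien-16,2-olide
Conditions: 2-nitrobenzenesulfonylhydrazide, Et3N, CH2Cl2, 25 °C
Reagents that add atoms: none
Why: Diimide, released from the sulfonylhydrazide, transfers two hydrogens in a concerted syn fashion; its rate drops steeply with olefin substitution, so only the disubstituted C9=C10 bond should be reduced. No metal is involved, so the allylic oxirane and the allylic lactone are not hydrogenolysed.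

Step 19
Reactants: 24 (1S,2R,3E,7E,11R,12S,13R)-11,12-epoxy-13-[(triethylsilyl)oxy]cembra-3,7-dien-16,2-olide
Product: 25 (1S,2R,3E,7E,11R,12S,13R)-17-(dimethylamino)-11,12-epoxy-13-[(triethylsilyl)oxy]cembra-3,7-dien-16,2-olide (C15 epimers)
Conditions: LiN(iPr)2, THF, −78 °C; CH2=NMe2+ I−, −78 to 25 °C
Reagents that add atoms: Eschenmoser's salt (N,N-dimethylmethyleneiminium iodide), C=[N+](C)C.[I-]
Why: Mannich reaction of the lactone enolate (C15 is the only acidic position) with the iminium salt forms the C15–C17 bond; the new C15 centre is removed in step 20.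

Step 20
Reactants: 25 (1S,2R,3E,7E,11R,12S,13R)-17-(dimethylamino)-11,12-epoxy-13-[(triethylsilyl)oxy]cembra-3,7-dien-16,2-olide
Product: 27 (1S,2S,3E,7E,11R,12S,13R)-11,12-epoxy-13-[(triethylsilyl)oxy]cembra-3,7,15(17)-trien-16,2-olide, via methiodide 26 (not isolated)
Conditions: MeI, MeOH, 25 °C; then aq. NaHCO3, EtOAc, 25 °C
Reagents that add atoms: none
Why: N-Methylation gives the quaternary ammonium salt, and mild base then eliminates trimethylamine (E1cB) to the exocyclic methylene lactone (the C2 descriptor changes by priority only).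

Step 21
Reactants: 27 (1S,2S,3E,7E,11R,12S,13R)-11,12-epoxy-13-[(triethylsilyl)oxy]cembra-3,7,15(17)-trien-16,2-olide
Product: 28 (1S,2S,3E,7E,11R,12R,13R)-11,12-epoxy-13-hydroxycembra-3,7,15(17)-trien-16,2-olide
Conditions: HF·pyridine, pyridine, THF, 0 °C
Reagents that add atoms: none
Why: Buffered fluoride cleaves the triethylsilyl ether without forming an alkoxide, so neither Payne migration nor oxa-Michael addition of the C13 oxygen to C17 should occur (the C12 descriptor changes by priority only).

Step 22
Reactants: 28 (1S,2S,3E,7E,11R,12R,13R)-11,12-epoxy-13-hydroxycembra-3,7,15(17)-trien-16,2-olide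
Product: 29 (1S,2S,3E,7E,11R,12S,13R)-13-acetoxy-11,12-epoxycembra-3,7,15(17)-trien-16,2-olide (CNP0146076.4)
Conditions: Ac2O, pyridine, 4-(dimethylamino)pyridine (cat.), CH2Cl2, 0 to 25 °C
Reagents that add atoms: acetic anhydride, CC(=O)OC(C)=O
Why: Nucleophile-catalysed acylation of the secondary alcohol with retention at C13.

## Compound list

1 | acrolein (prop-2-enal) | C=CC=O | starting material
2 | 2-(triphenyl-λ5-phosphanylidene)propanal | CC(C=O)=P(c1ccccc1)(c1ccccc1)c1ccccc1 | starting material
3 | (2E)-2-methylpenta-2,4-dienal | C=C/C=C(\C)C=O | intermediate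
4 | ethyl (2E)-but-2-enoate | C/C=C/C(=O)OCC | starting material
5 | [(1-ethoxybuta-1,3-dien-1-yl)oxy]trimethylsilane (C1 geometry undefined) | C=CC=C(OCC)O[Si](C)(C)C | intermediate
6 | ethyl (2E,6E)-5-hydroxy-6-methylnona-2,6,8-trienoate (racemate) | CCOC(=O)/C=C/CC(O)/C(C)=C/C=C | intermediate
7 | ethyl (2E,5R,6E)-5-hydroxy-6-methylnona-2,6,8-trienoate | CCOC(=O)/C=C/C[C@@H](O)/C(C)=C/C=C | intermediate
8 | ethyl (2E,5R,6E)-5-[(tert-butyldimethylsilyl)oxy]-6-methylnona-2,6,8-trienoate | CCOC(=O)/C=C/C[C@@H](O[Si](C)(C)C(C)(C)C)/C(C)=C/C=C | intermediate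
9 | (2E,5R,6E)-5-[(tert-butyldimethylsilyl)oxy]-6-methylnona-2,6,8-trien-1-ol | OC/C=C/C[C@@H](O[Si](C)(C)C(C)(C)C)/C(C)=C/C=C | intermediate
10 | [(2S,3S)-3-{(2R,3E)-2-[(tert-butyldimethylsilyl)oxy]-3-methylhexa-3,5-dien-1-yl}oxiran-2-yl]methanol | OC[C@@H]1O[C@H]1C[C@@H](O[Si](C)(C)C(C)(C)C)/C(C)=C/C=C | intermediate
11 | ethoxyethyne | CCOC#C | starting material
12 | (2R,3S,5R,6E)-5-[(tert-butyldimethylsilyl)oxy]-3-(ethoxyethynyl)-6-methylnona-6,8-diene-1,2-diol | CCOC#C[C@H](C[C@@H](O[Si](C)(C)C(C)(C)C)/C(C)=C/C=C)[C@H](CO)O | intermediate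
13 | (4S,5R)-4-{(2R,3E)-2-[(tert-butyldimethylsilyl)oxy]-3-methylhexa-3,5-dien-1-yl}-5-(hydroxymethyl)oxolan-2-one | O=C1C[C@H](C[C@@H](O[Si](C)(C)C(C)(C)C)/C(C)=C/C=C)[C@H](CO)O1 | intermediate
14 | (2R,3S)-3-{(2R,3E)-2-[(tert-butyldimethylsilyl)oxy]-3-methylhexa-3,5-dien-1-yl}-5-oxooxolane-2-carbaldehyde | O=C1C[C@H](C[C@@H](O[Si](C)(C)C(C)(C)C)/C(C)=C/C=C)[C@H](C=O)O1 | intermediate
15 | (4S,5R)-4-{(2R,3E)-2-[(tert-butyldimethylsilyl)oxy]-3-methylhexa-3,5-dien-1-yl}-5-(1-hydroxy-2-methylprop-2-en-1-yl)oxolan-2-one (carbinol epimers) | O=C1C[C@H](C[C@@H](O[Si](C)(C)C(C)(C)C)/C(C)=C/C=C)[C@H](C(O)C(C)=C)O1 | intermediate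
16 | (4S,5R)-4-{(2R,3E)-2-[(tert-butyldimethylsilyl)oxy]-3-methylhexa-3,5-dien-1-yl}-5-[1-(ethenyloxy)-2-methylprop-2-en-1-yl]oxolan-2-one (ether-carbon epimers) | O=C1C[C@H](C[C@@H](O[Si](C)(C)C(C)(C)C)/C(C)=C/C=C)[C@H](C(OC=C)C(C)=C)O1 | intermediate
17 | (4S,5R)-4-{(2R,3E)-2-[(tert-butyldimethylsilyl)oxy]-3-methylhexa-3,5-dien-1-yl}-5-[(1E)-2-methyl-5-oxopent-1-en-1-yl]oxolan-2-one | O=C1C[C@H](C[C@@H](O[Si](C)(C)C(C)(C)C)/C(C)=C/C=C)[C@H](/C=C(\C)CCC=O)O1 | intermediate
18 | (4S,5R)-4-{(2R,3E)-2-[(tert-butyldimethylsilyl)oxy]-3-methylhexa-3,5-dien-1-yl}-5-[(1E,5E)-2,6-dimethyl-7-oxohepta-1,5-dien-1-yl]oxolan-2-one | O=C1C[C@H](C[C@@H](O[Si](C)(C)C(C)(C)C)/C(C)=C/C=C)[C@H](/C=C(\C)CC/C=C(\C)C=O)O1 | intermediate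
19 | (4S,5R)-4-{(2R,3E)-2-[(tert-butyldimethylsilyl)oxy]-3-methylhexa-3,5-dien-1-yl}-5-[(1E,5E)-2,6-dimethylocta-1,5,7-trien-1-yl]oxolan-2-one | O=C1C[C@H](C[C@@H](O[Si](C)(C)C(C)(C)C)/C(C)=C/C=C)[C@H](/C=C(\C)CC/C=C(\C)C=C)O1 | intermediate
20 | (4S,5R)-5-[(1E,5E)-2,6-dimethylocta-1,5,7-trien-1-yl]-4-[(2R,3E)-2-hydroxy-3-methylhexa-3,5-dien-1-yl]oxolan-2-one | O=C1C[C@H](C[C@@H](O)/C(C)=C/C=C)[C@H](/C=C(\C)CC/C=C(\C)C=C)O1 | intermediate
21 | (4S,5R)-5-[(1E,5E)-2,6-dimethylocta-1,5,7-trien-1-yl]-4-{(2R)-2-[(2R,3R)-3-ethenyl-2-methyloxiran-2-yl]-2-hydroxyethyl}oxolan-2-one | O=C1C[C@H](C[C@@H](O)[C@@]2(C)O[C@@H]2C=C)[C@H](/C=C(\C)CC/C=C(\C)C=C)O1 | intermediate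
22 | (4S,5R)-5-[(1E,5E)-2,6-dimethylocta-1,5,7-trien-1-yl]-4-{(2R)-2-[(2S,3R)-3-ethenyl-2-methyloxiran-2-yl]-2-[(triethylsilyl)oxy]ethyl}oxolan-2-one | O=C1C[C@H](C[C@@H](O[Si](CC)(CC)CC)[C@@]2(C)O[C@@H]2C=C)[C@H](/C=C(\C)CC/C=C(\C)C=C)O1 | intermediate
23 | (1S,2R,3E,7E,11R,12S,13R)-11,12-epoxy-13-[(triethylsilyl)oxy]cembra-3,7,9-trien-16,2-olide (C9=C10 geometry undefined) | C1C(=O)O[C@H]2/C=C(\C)CC/C=C(\C)C=C[C@H]3O[C@]3(C)[C@H](O[Si](CC)(CC)CC)C[C@@H]12 | intermediate
24 | (1S,2R,3E,7E,11R,12S,13R)-11,12-epoxy-13-[(triethylsilyl)oxy]cembra-3,7-dien-16,2-olide | C1C(=O)O[C@H]2/C=C(\C)CC/C=C(\C)CC[C@H]3O[C@]3(C)[C@H](O[Si](CC)(CC)CC)C[C@@H]12 | intermediate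
25 | (1S,2R,3E,7E,11R,12S,13R)-17-(dimethylamino)-11,12-epoxy-13-[(triethylsilyl)oxy]cembra-3,7-dien-16,2-olide (C15 epimers) | CN(C)CC1C(=O)O[C@H]2/C=C(\C)CC/C=C(\C)CC[C@H]3O[C@]3(C)[C@H](O[Si](CC)(CC)CC)C[C@@H]12 | intermediate
26 | N,N,N-trimethylammonium iodide (methiodide) of 25 | C[N+](C)(C)CC1C(=O)O[C@H]2/C=C(\C)CC/C=C(\C)CC[C@H]3O[C@]3(C)[C@H](O[Si](CC)(CC)CC)C[C@@H]12.[I-] | intermediate
27 | (1S,2S,3E,7E,11R,12S,13R)-11,12-epoxy-13-[(triethylsilyl)oxy]cembra-3,7,15(17)-trien-16,2-olide | C=C1C(=O)O[C@H]2/C=C(\C)CC/C=C(\C)CC[C@H]3O[C@]3(C)[C@H](O[Si](CC)(CC)CC)C[C@@H]12 | intermediate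
28 | (1S,2S,3E,7E,11R,12R,13R)-11,12-epoxy-13-hydroxycembra-3,7,15(17)-trien-16,2-olide | C=C1C(=O)O[C@H]2/C=C(\C)CC/C=C(\C)CC[C@H]3O[C@]3(C)[C@H](O)C[C@@H]12 | intermediate
29 | (1S,2S,3E,7E,11R,12S,13R)-13-acetoxy-11,12-epoxycembra-3,7,15(17)-trien-16,2-olide (CNP0146076.4) | C=C1C(=O)O[C@H]2/C=C(\C)CC/C=C(\C)CC[C@H]3O[C@]3(C)[C@H](OC(C)=O)C[C@@H]12 | target

## Step count and least certain steps

Total step count: 22. Longest linear sequence: 21 steps (step 1, then steps 3 to 22; step 2 is a one-step side branch).

Step 17 (key step). What may go wrong: cross-metathesis between molecules (dimers, oligomers) overtaking ring closure. Loading of the catalyst on the diene terminus gives a conjugated, sluggish alkylidene and the vinyl oxirane is hindered; metathesis at the inner C7=C8 bond would also truncate the ring. Fallback (relay ring-closing metathesis, which fixes where the metal loads), setting out from enal 18 and returning at 23: Wittig reaction of 18 with the ylide from (hex-5-en-1-yl)triphenylphosphonium bromide and KN(SiMe3)2 should give the relay-armed tetraene silyl ether F1. Bu4NF/AcOH as in step 14 gives the relay dienol F2, epoxidation as in step 15 gives the relay epoxy alcohol F3, and silylation as in step 16 gives the relay substrate F4. With RuCl2(H2IMes)(PCy3)(=CHPh) the catalyst loads on the unhindered terminal olefin of the tether, expels cyclopentene and is thereby delivered to C9, from where it closes onto the vinyl oxirane to give 23.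

Step 11. What may go wrong: incomplete vinyl transfer to the hindered carbinol, and partial loss of E selectivity at C3=C4, because the aldehyde-type rearrangement has no axial substituent that penalises the Z-chair. Fallback, from 15 back to 17: Eschenmoser–Claisen rearrangement with N,N-dimethylacetamide dimethyl acetal (toluene, 110 °C), in which the dimethylamino group makes the Z-chair prohibitive, should give the (E)-configured dimethylamide F5. Chemoselective reduction of the tertiary amide (Tf2O, 2-fluoropyridine, CH2Cl2, −78 °C; Et3SiH; aqueous citric acid) then gives aldehyde 17 with the lactone untouched.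

Step 8. What may go wrong: attack of the alane at C2 instead of C1, and ionisation or loss of the dienylic silyl ether, or drift to the six-membered lactone through the primary hydroxyl, during the acid hydration. Fallback, from 10 back to 13: opening with Et2AlC≡CSiMe3 (from ethynyltrimethylsilane, n-BuLi and Et2AlCl) gives the silylalkynyl diol F6, and K2CO3 in methanol gives the terminal alkynyl diol F7. Oxidative cyclisation of the homopropargylic alcohol through a Ru vinylidene (CpRu(cod)Cl, tri(2-furyl)phosphine, N-hydroxysuccinimide, Bu4NBr, NaHCO3, aqueous DMF) then gives lactone 13 without any acid.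

Step 15. What may go wrong: opening of the product, a vinyl oxirane with a neighbouring hydroxyl group, by isopropoxide or tartrate on the Lewis-acidic titanium centre. Fallback, from 20 back to 21: substrate-controlled epoxidation with VO(acac)2 and t-BuOOH (benzene, 0 to 25 °C). The hydroxyl group directs the oxidant, and the methyl group on C12 (allylic 1,2-strain) steers it to the same erythro face, with a small amount of a non-nucleophilic catalyst. This fallback makes no new compound (F0).

Step 18. What may go wrong: reduction beyond C9=C10 when excess reagent is needed, or stalling because diimide is lost by disproportionation. Fallback, from 23 back to 24: homogeneous hydrogenation with RhCl(PPh3)3 under H2 (benzene, 25 °C), which selects by olefin substitution at a metal centre instead of by a pericyclic hydrogen transfer and is much less prone than palladium to cleave allylic C–O bonds. This fallback makes no new compound (F0).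

## Further compounds

F1 | step 17 | (4S,5R)-4-{(2R,3E)-2-[(tert-butyldimethylsilyl)oxy]-3-methylhexa-3,5-dien-1-yl}-5-[(1E,5E)-2,6-dimethyltrideca-1,5,7,12-tetraen-1-yl]oxolan-2-one (C7=C8 of the side chain undefined) | O=C1C[C@H](C[C@@H](O[Si](C)(C)C(C)(C)C)/C(C)=C/C=C)[C@H](/C=C(\C)CC/C=C(\C)C=CCCCC=C)O1
F2 | step 17 | (4S,5R)-5-[(1E,5E)-2,6-dimethyltrideca-1,5,7,12-tetraen-1-yl]-4-[(2R,3E)-2-hydroxy-3-methylhexa-3,5-dien-1-yl]oxolan-2-one | O=C1C[C@H](C[C@@H](O)/C(C)=C/C=C)[C@H](/C=C(\C)CC/C=C(\C)C=CCCCC=C)O1
F3 | step 17 | (4S,5R)-5-[(1E,5E)-2,6-dimethyltrideca-1,5,7,12-tetraen-1-yl]-4-{(2R)-2-[(2R,3R)-3-ethenyl-2-methyloxiran-2-yl]-2-hydroxyethyl}oxolan-2-one | O=C1C[C@H](C[C@@H](O)[C@@]2(C)O[C@@H]2C=C)[C@H](/C=C(\C)CC/C=C(\C)C=CCCCC=C)O1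
F4 | step 17 | (4S,5R)-5-[(1E,5E)-2,6-dimethyltrideca-1,5,7,12-tetraen-1-yl]-4-{(2R)-2-[(2S,3R)-3-ethenyl-2-methyloxiran-2-yl]-2-[(triethylsilyl)oxy]ethyl}oxolan-2-one | O=C1C[C@H](C[C@@H](O[Si](CC)(CC)CC)[C@@]2(C)O[C@@H]2C=C)[C@H](/C=C(\C)CC/C=C(\C)C=CCCCC=C)O1
F5 | step 11 | (4E)-5-[(2R,3S)-3-{(2R,3E)-2-[(tert-butyldimethylsilyl)oxy]-3-methylhexa-3,5-dien-1-yl}-5-oxooxolan-2-yl]-N,N,4-trimethylpent-4-enamide | O=C1C[C@H](C[C@@H](O[Si](C)(C)C(C)(C)C)/C(C)=C/C=C)[C@H](/C=C(\C)CCC(=O)N(C)C)O1
F6 | step 8 | (2R,3S,5R,6E)-5-[(tert-butyldimethylsilyl)oxy]-6-methyl-3-[(trimethylsilyl)ethynyl]nona-6,8-diene-1,2-diol | C[Si](C)(C)C#C[C@H](C[C@@H](O[Si](C)(C)C(C)(C)C)/C(C)=C/C=C)[C@H](CO)O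
F7 | step 8 | (2R,3S,5R,6E)-5-[(tert-butyldimethylsilyl)oxy]-3-ethynyl-6-methylnona-6,8-diene-1,2-diol | C#C[C@H](C[C@@H](O[Si](C)(C)C(C)(C)C)/C(C)=C/C=C)[C@H](CO)O
F0 | step 15 | none | none
F0 | step 18 | none | none
A1 | alternative 1 | (2E,6E)-9-chloro-8-hydroxy-3,7-dimethylnona-2,6-dien-1-yl 2,2-dimethylpropanoate (racemate) | ClCC(O)/C(C)=C/CC/C(C)=C/COC(=O)C(C)(C)C
A2 | alternative 1 | erythro epoxy chlorohydrin pivalate with C11, C12 and C13 configured as in 29 | ClC[C@@H](O)[C@@]1(C)O[C@@H]1CC/C(C)=C/COC(=O)C(C)(C)C
A3 | alternative 2 | open-chain C6 allylic bromide / C5 phenyl sulfone with the 11,12-oxirane and three tert-butyldimethylsilyl ethers | BrC/C=C(\C)CC[C@H]1O[C@]1(C)[C@H](O[Si](C)(C)C(C)(C)C)C[C@@H](C(=C)CO[Si](C)(C)C(C)(C)C)[C@@H](O[Si](C)(C)C(C)(C)C)/C=C(\C)CS(=O)(=O)c1ccccc1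
A4 | alternative 2 | macrocyclic C5 phenyl sulfone (both C5 epimers) | C2/C=C(\C)CC[C@H]1O[C@]1(C)[C@H](O[Si](C)(C)C(C)(C)C)C[C@@H](C(=C)CO[Si](C)(C)C(C)(C)C)[C@@H](O[Si](C)(C)C(C)(C)C)/C=C(\C)C2S(=O)(=O)c1ccccc1
A5 | alternative 3 | open-chain C13 aldehyde with a C11≡C12 methyl alkyne and two tert-butyldimethylsilyl ethers | O=CC[C@@H](C(=C)CO[Si](C)(C)C(C)(C)C)[C@@H](O[Si](C)(C)C(C)(C)C)/C=C(\C)CC/C=C(\C)CCC#CC
A6 | alternative 3 | macrocyclic (E)-allylic alcohol at C13 | O[C@@H]1C[C@@H](C(=C)CO[Si](C)(C)C(C)(C)C)[C@@H](O[Si](C)(C)C(C)(C)C)/C=C(\C)CC/C=C(\C)CC/C=C1\C
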